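**Retrosynthetic overview**
- Target ⇒ ring A bromo ketone + tricyclic primary iodide; the last bond made is CH2–C(OH), by a samarium Barbier addition.
- Iodide ⇒ exocyclic-methylene bromo lactone (hydroboration–iodination sets C1); the C4 bromide ⇒ C4 ketone (bulky hydride, then Appel inversion).
- Key disconnection: the lactone C7–O8 bond, opened together with C1–C7a, back to a monocyclic enyne keto amide; a gold-catalysed, amide-terminated carbolactonization closes the cyclopentane and the lactone at once and releases the auxiliary.
- Enyne keto amide ⇒ 2-methoxy-5-methylbenzamide of a prolinol ether by Birch reduction–alkylation (sets quaternary C3a).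
- Ring A ketone ⇒ sulcatone enol acetate by catalytic enantioselective bromonium cyclization. Ring order: the six-membered carbocycle comes from the arene, then cyclopentane and lactone form together; ring A is made separately and joined last.

Assumption: the (R)-prolinol auxiliary is taken to give the configuration drawn, by analogy with its parent system; both antipodes are available if the sense proves opposite. The thiophosphoramide catalyst is also available as either enantiomer, and the one that gives (R)-4 is used in step 2.

Locants of the tricyclic core follow hydrindane numbering (C1–C7a); C9 is the lactone carbonyl carbon on C3a and O8 the lactone oxygen on C7.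

Step 1
Reactants: 1 6-methylhept-5-en-2-one (sulcatone)
Product: 3 6-methylhepta-1,5-dien-2-yl acetate, via potassium enolate 2 (not isolated)
Conditions: KN(SiMe3)2, THF, −78 °C; then Ac2O, −78 °C to 0 °C
Reagents that add atoms: acetic anhydride, CC(=O)OC(C)=O
Why: Kinetic deprotonation of the methyl ketone at the methyl group by a hindered potassium amide and O-acylation of the potassium enolate give the terminal enol acetate (enol ester formation), with no stereocentre formed.

Step 2
Reactants: 3 6-methylhepta-1,5-dien-2-yl acetate
Product: 4 (R)-4-bromo-3,3-dimethylcyclohexan-1-one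
Conditions: 1,3-dibromo-5,5-dimethylhydantoin (1.0 equiv), the appropriate enantiomer of 3,3'-bis(2,4,6-triisopropylphenyl)-1,1'-binaphthyl-2,2'-diyl N-triflylthiophosphoramide (10 mol %), toluene/CH2Cl2, −90 °C; aq. NaHCO3/Na2S2O3 work-up
Reagents that add atoms: 1,3-dibromo-5,5-dimethylhydantoin, CC1(C)N(Br)C(=O)N(Br)C1=O
Why: Proposed new method: enantioselective bromonium carbocyclization terminated by an enol acetate, in which the Lewis-basic P=S of the chiral thiophosphoramide takes Br+ from the hydantoin and delivers it to one face of the more electron-rich trisubstituted alkene, the enol acetate CH2 terminus attacks the tertiary carbon through a chair with bromine equatorial, and the acetoxycarbenium ion sheds its acetyl group to give the ketone directly (so no alkene regioisomers arise and the CHBr centre is set as R), the closest known reaction type being the chiral Lewis base/dibromohydantoin-catalysed bromocyclization of homogeranylarenes with arene terminators.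

Step 3
Reactants: 5 2-methoxy-5-methylbenzoic acid; 6 (R)-2-(methoxymethyl)pyrrolidine
Product: 8 (R)-(2-methoxy-5-methylphenyl)[2-(methoxymethyl)pyrrolidin-1-yl]methanone, via acid chloride 7 (not isolated)
Conditions: (COCl)2, cat. DMF, CH2Cl2, 0 °C to rt; then 6, Et3N, CH2Cl2, 0 °C
Reagents that add atoms: none
Why: Amide formation by acylation of the secondary amine with the acid chloride, leaving the auxiliary stereocentre untouched.

Step 4
Reactants: 8 (R)-(2-methoxy-5-methylphenyl)[2-(methoxymethyl)pyrrolidin-1-yl]methanone; 9 (4-bromobut-1-yn-1-yl)trimethylsilane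
Product: 11 [(1S)-2-methoxy-5-methyl-1-(4-trimethylsilylbut-3-yn-1-yl)cyclohexa-2,5-dien-1-yl][(2R)-2-(methoxymethyl)pyrrolidin-1-yl]methanone, via potassium dienolate 10 (not isolated)
Conditions: K (2.2 equiv), NH3/THF, t-BuOH (1 equiv), −78 °C; piperylene; then 9, −78 °C to −33 °C
Reagents that add atoms: none
Why: Schultz asymmetric Birch reduction–alkylation, in which 1,4-reduction gives the chelated potassium amide dienolate that is alkylated at C1 on the face away from the methoxymethyl arm, setting the quaternary stereocentre (1S, the future C3a) with high diastereoselectivity.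

Step 5
Reactants: 11 [(1S)-2-methoxy-5-methyl-1-(4-trimethylsilylbut-3-yn-1-yl)cyclohexa-2,5-dien-1-yl][(2R)-2-(methoxymethyl)pyrrolidin-1-yl]methanone
Product: 13 (2S)-2-(but-3-yn-1-yl)-4-methyl-2-{[(2R)-2-(methoxymethyl)pyrrolidin-1-yl]carbonyl}cyclohex-3-en-1-one, via desilylated alkyne 12 (not isolated)
Conditions: K2CO3, MeOH, rt; then 1 M HCl to pH 1, rt
Reagents that add atoms: water, O
Why: Protodesilylation of the alkynylsilane by methoxide followed by acid hydrolysis of the methyl enol ether to the ketone, with the trisubstituted alkene held out of conjugation by the quaternary carbon, which is itself unaffected.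

Step 6
Reactants: 13 (2S)-2-(but-3-yn-1-yl)-4-methyl-2-{[(2R)-2-(methoxymethyl)pyrrolidin-1-yl]carbonyl}cyclohex-3-en-1-one
Product: 15 (3aS,7S,7aS)-7-methyl-1-methylidene-hexahydro-3a,7-(epoxymethano)indene-4,9-dione, via iminium ether acetate 14 (not isolated)
Conditions: [Au(NCMe){P(t-Bu)2(biphenyl-2-yl)}]SbF6 (5 mol %), AcOH (2 equiv), H2O (5 equiv), CH2Cl2, 0 °C to rt
Reagents that add atoms: water, O
Why: Proposed new method: carboxamide-terminated 5-exo-dig cyclization of the 1,6-enyne by monovalent gold, in which the ring alkene adds to the gold-activated alkyne on the face that carries the tether (cis ring fusion, C7a), the developing tertiary cation (cyclopropyl gold carbene) at C7 is opened anti by the amide oxygen held on the opposite face (lactone C–O bond, C7), protodeauration frees the catalyst and water hydrolyses the iminium ether to the lactone while releasing the auxiliary, the closest known reaction types being the gold- or platinum-catalysed alkoxy- and hydroxycyclization of 1,6-enynes with external alcohols or water and the halolactonization of the same Birch-derived amides.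

Step 7
Reactants: 15 (3aS,7S,7aS)-7-methyl-1-methylidene-hexahydro-3a,7-(epoxymethano)indene-4,9-dione
Product: 16 (3aS,4S,7S,7aS)-4-hydroxy-7-methyl-1-methylidene-octahydro-3a,7-(epoxymethano)inden-9-one
Conditions: LiBH(s-Bu)3, THF, −78 °C; H2O quench
Reagents that add atoms: none
Why: Ketone reduction by a bulky trialkylborohydride, where hydride enters equatorially from the lactone side because the opposite face of C4 is blocked by the axial C1 of the cyclopentane (1,3-diaxial), giving the axial alcohol (4S) while the lactone survives at −78 °C.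

Step 8
Reactants: 16 (3aS,4S,7S,7aS)-4-hydroxy-7-methyl-1-methylidene-octahydro-3a,7-(epoxymethano)inden-9-one
Product: 18 (3aR,4R,7S,7aS)-4-bromo-7-methyl-1-methylidene-octahydro-3a,7-(epoxymethano)inden-9-one, via alkoxyphosphonium bromide 17 (not isolated)
Conditions: PPh3, CBr4, toluene, rt to 60 °C
Reagents that add atoms: carbon tetrabromide, BrC(Br)(Br)Br
Why: Appel reaction, in which bromide displaces the axial alkoxyphosphonium group by SN2 with inversion to give the equatorial bromide (4R), with ionisation and rearrangement disfavoured by the acyl-bearing quaternary neighbour, as in related neopentylic brominations of terpenoid alcohols.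

Step 9
Reactants: 18 (3aR,4R,7S,7aS)-4-bromo-7-methyl-1-methylidene-octahydro-3a,7-(epoxymethano)inden-9-one
Product: 20 (1S,3aR,4R,7S,7aS)-4-bromo-1-(iodomethyl)-7-methyl-octahydro-3a,7-(epoxymethano)inden-9-one, via alkyldicyclohexylborane 19 (not isolated)
Conditions: (c-C6H11)2BH, THF, 0 °C to rt; then NaOAc, ICl, MeOH, 0 °C
Reagents that add atoms: iodine monochloride, ClI
Why: Hydroboration–iodination, in which the bulky borane adds anti-Markovnikov and syn from the convex face of the cis-hydrindane (the face of C7a–H), so the new C1–H lies on that face and the CH2 group ends cis to C7, and base-induced iododeboronation then transfers the primary alkyl group to iodine without touching C1.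

Step 10
Reactants: 20 (1S,3aR,4R,7S,7aS)-4-bromo-1-(iodomethyl)-7-methyl-octahydro-3a,7-(epoxymethano)inden-9-one; 4 (R)-4-bromo-3,3-dimethylcyclohexan-1-one
Product: 22 (1R,4R)-4-bromo-1-{[(1R,3aR,4R,7S,7aS)-4-bromo-7-methyl-9-oxo-octahydro-3a,7-(epoxymethano)inden-1-yl]methyl}-3,3-dimethylcyclohexan-1-ol (target), via alkylsamarium diiodide 21 (not isolated)
Conditions: SmI2 (2.5 equiv), NiI2 (2 mol %), 4 (1.5 equiv), THF, 0 °C to rt
Reagents that add atoms: none
Why: Samarium Barbier reaction, in which only the primary iodide is reduced (secondary bromides and the lactone are inert to SmI2 without HMPA) and the alkylsamarium adds to the ketone equatorially, anti to the axial C3 methyl of the chair that has bromine equatorial, giving the axial tertiary alcohol cis to bromine (1R), with any minor C1 epimer from the bromine-axial chair removed by chromatography.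

**Compound list**
1 | 6-methylhept-5-en-2-one (sulcatone) | CC(=O)CCC=C(C)C | starting material
2 | potassium 6-methylhepta-1,5-dien-2-olate | [K+].[O-]C(=C)CCC=C(C)C | intermediate
3 | 6-methylhepta-1,5-dien-2-yl acetate | CC(=O)OC(=C)CCC=C(C)C | intermediate
4 | (R)-4-bromo-3,3-dimethylcyclohexan-1-one | O=C1CC[C@@H](Br)C(C)(C)C1 | intermediate
5 | 2-methoxy-5-methylbenzoic acid | COc1ccc(C)cc1C(=O)O | starting material
6 | (R)-2-(methoxymethyl)pyrrolidine | COC[C@H]1CCCN1 | starting material
7 | 2-methoxy-5-methylbenzoyl chloride | COc1ccc(C)cc1C(Cl)=O | intermediate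
8 | (R)-(2-methoxy-5-methylphenyl)[2-(methoxymethyl)pyrrolidin-1-yl]methanone | COC[C@H]1CCCN1C(=O)c1cc(C)ccc1OC | intermediate
9 | (4-bromobut-1-yn-1-yl)trimethylsilane | C[Si](C)(C)C#CCCBr | starting material
10 | potassium amide dienolate from 1,4-reduction of 8 | COC[C@H]1CCCN1C([O-])=C1C=C(C)CC=C1OC.[K+] | intermediate
11 | [(1S)-2-methoxy-5-methyl-1-(4-trimethylsilylbut-3-yn-1-yl)cyclohexa-2,5-dien-1-yl][(2R)-2-(methoxymethyl)pyrrolidin-1-yl]methanone | C[Si](C)(C)C#CCC[C@@]1(C(=O)N2CCC[C@@H]2COC)C(OC)=CCC(C)=C1 | intermediate
12 | [(1S)-1-(but-3-yn-1-yl)-2-methoxy-5-methylcyclohexa-2,5-dien-1-yl][(2R)-2-(methoxymethyl)pyrrolidin-1-yl]methanone | C#CCC[C@@]1(C(=O)N2CCC[C@@H]2COC)C(OC)=CCC(C)=C1 | intermediate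
13 | (2S)-2-(but-3-yn-1-yl)-4-methyl-2-{[(2R)-2-(methoxymethyl)pyrrolidin-1-yl]carbonyl}cyclohex-3-en-1-one | C#CCC[C@@]1(C(=O)N2CCC[C@@H]2COC)C(=O)CCC(C)=C1 | intermediate
14 | tricyclic iminium ether acetate (O8 bonded to C7; C9=N+ of the auxiliary) | C=C1CC[C@@]23C(=[N+]4CCC[C@@H]4COC)O[C@@](C)(CCC2=O)[C@@H]13.CC(=O)[O-] | intermediate
15 | (3aS,7S,7aS)-7-methyl-1-methylidene-hexahydro-3a,7-(epoxymethano)indene-4,9-dione | C=C1CC[C@@]23C(=O)O[C@@](C)(CCC2=O)[C@@H]13 | intermediate
16 | (3aS,4S,7S,7aS)-4-hydroxy-7-methyl-1-methylidene-octahydro-3a,7-(epoxymethano)inden-9-one (axial OH, anti to the lactone bridge) | C=C1CC[C@@]23C(=O)O[C@@](C)(CC[C@@H]2O)[C@@H]13 | intermediate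
17 | alkoxytriphenylphosphonium bromide of 16 | C=C1CC[C@@]23C(=O)O[C@@](C)(CC[C@@H]2O[P+](c2ccccc2)(c2ccccc2)c2ccccc2)[C@@H]13.[Br-] | intermediate
18 | (3aR,4R,7S,7aS)-4-bromo-7-methyl-1-methylidene-octahydro-3a,7-(epoxymethano)inden-9-one (equatorial Br) | C=C1CC[C@@]23C(=O)O[C@@](C)(CC[C@H]2Br)[C@@H]13 | intermediate
19 | B-alkyldicyclohexylborane from 18 (boron on the C1 methylene) | C1CCCCC1B(C1CCCCC1)C[C@H]1CC[C@@]23C(=O)O[C@@](C)(CC[C@H]2Br)[C@@H]13 | intermediate
20 | (1S,3aR,4R,7S,7aS)-4-bromo-1-(iodomethyl)-7-methyl-octahydro-3a,7-(epoxymethano)inden-9-one | IC[C@H]1CC[C@@]23C(=O)O[C@@](C)(CC[C@H]2Br)[C@@H]13 | intermediate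
21 | alkylsamarium diiodide from 20 | I[Sm](I)C[C@H]1CC[C@@]23C(=O)O[C@@](C)(CC[C@H]2Br)[C@@H]13 | intermediate
22 | (1R,4R)-4-bromo-1-{[(1R,3aR,4R,7S,7aS)-4-bromo-7-methyl-9-oxo-octahydro-3a,7-(epoxymethano)inden-1-yl]methyl}-3,3-dimethylcyclohexan-1-ol | CC1(C)C[C@](O)(C[C@H]2CC[C@@]34C(=O)O[C@@](C)(CC[C@H]3Br)[C@@H]24)CC[C@H]1Br | target

**Step count:** 10 steps in total. Longest linear sequence: 8 steps (5 to 22, steps 3 to 10); the ring A branch is 2 steps.

**Three steps most likely to fail**

Step 2 (proposed new asymmetric bromocyclization): the enol acetate may be brominated directly, or the enantioselectivity may be low. The fallback sets out from 3 and comes back at 4. Compound 3 is cyclised without enantiocontrol by the stoichiometric bromonium source Et2SBr·SbBrCl5 in nitromethane at −25 °C to racemic 4-bromo-3,3-dimethylcyclohexanone F1. This is ketalised with (R,R)-hydrobenzoin (TsOH, toluene, removal of water), and the two diastereomeric ketals are separated by chromatography or crystallisation. The (R)-bromo ketone (R,R)-hydrobenzoin ketal F2 is then hydrolysed (2 M HCl, THF) to 4. This replaces catalytic enantiocontrol by a classical resolution, using a known bromonium cation–olefin cyclization and ketal chemistry.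

Step 4 (Birch reduction–alkylation): the hindered dienolate may eliminate HBr from the homopropargylic bromide instead of being alkylated, and everything downstream depends on this stereocentre. The fallback sets out from 8 and comes back at 13. The dienolate from 8 is alkylated under the same Birch conditions with 2-(2-bromoethyl)-1,3-dioxolane, giving the dioxolane-protected diene amide F3. Aqueous HCl in THF hydrolyses both the enol ether and the acetal to the keto aldehyde F4. Ohira–Bestmann homologation (dimethyl (1-diazo-2-oxopropyl)phosphonate, K2CO3, MeOH) then converts the aldehyde into the terminal alkyne 13. The alkyne is thus built after the alkylation instead of being carried in the electrophile.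

Step 6 (proposed new gold carbolactonization): the cation may eliminate or rearrange instead of being trapped, the alkyne may be hydrated, or the released amine may poison the catalyst. The fallback uses known chemistry, sets out from 13 and comes back at 15. Palladium-catalysed enyne cycloisomerization (Pd(OAc)2, PPh3, toluene, 60 °C; Alder-ene type) closes the cyclopentane on the tether face and gives the cis-fused diene amide F5, with the exocyclic methylene at C1 and the ring alkene moved to C6=C7. Iodolactonization (I2, THF/H2O) of the trisubstituted alkene by the amide carbonyl then forms the lactone C–O bond at C7 anti to iodine, releases the auxiliary and gives the iodo lactone F6. Radical deiodination (Bu3SnH, AIBN, benzene, 80 °C) gives 15. The isomeric C7 exocyclic alkene, if formed, converges on 15 by the same two operations.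

**Further compounds**
F1 | step 2 | racemic 4-bromo-3,3-dimethylcyclohexan-1-one | O=C1CCC(Br)C(C)(C)C1
F2 | step 2 | (R,R)-hydrobenzoin ketal of (R)-4-bromo-3,3-dimethylcyclohexanone | CC1(C)CC2(CC[C@H]1Br)O[C@H](c1ccccc1)[C@@H](c1ccccc1)O2
F3 | step 4 | [(1S)-1-[2-(1,3-dioxolan-2-yl)ethyl]-2-methoxy-5-methylcyclohexa-2,5-dien-1-yl][(2R)-2-(methoxymethyl)pyrrolidin-1-yl]methanone | O1CCOC1CC[C@@]2(C(=O)N3CCC[C@@H]3COC)C(OC)=CCC(C)=C2
F4 | step 4 | 3-[(1S)-3-methyl-1-{[(2R)-2-(methoxymethyl)pyrrolidin-1-yl]carbonyl}-6-oxocyclohex-2-en-1-yl]propanal | O=CCC[C@@]1(C(=O)N2CCC[C@@H]2COC)C(=O)CCC(C)=C1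
F5 | step 6 | cis-fused diene amide (1-methylidene, C6=C7 alkene, 4-ketone, auxiliary amide on C3a) | C=C1CC[C@@]2(C(=O)N3CCC[C@@H]3COC)C(=O)CC=C(C)[C@@H]12
F6 | step 6 | 6-iodo derivative of keto lactone 15 (iodine anti to O8) | C=C1CC[C@@]23C(=O)O[C@@](C)([C@H](I)CC2=O)[C@@H]13
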